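## Structural features

The target is a cembrane: one fourteen-membered carbocycle (C1–C14) with no second carbocycle, carrying a trisubstituted oxirane fused at C12–C13. Three groups of stereo-elements must be delivered: the acetoxy-bearing allylic carbon C1 (S), the ring carbon C6 (R) with its 2-acetoxypropan-2-yl group (C15), and the cis epoxide C12 (S)/C13 (R). In addition, C2=C3 is E and C8=C9 is Z, both trisubstituted. C12 and C13 are contiguous and C1 stands 1,3 to C13 through C14, whereas C6 is at least four ring atoms away from all of them and cannot control them. The fragile parts are the epoxide (acid, Lewis acid, neighbouring carbanions or borates), the allylic acetate at C1 (ionisation, zerovalent palladium) and the tertiary acetate at C15 (hydride, elimination). The real difficulty is the combination of remote absolute stereocontrol (C1/C12/C13 against C6), a Z-trisubstituted olefin inside the ring, and closure of the macrocycle without scrambling either. The key step exploits the six-atom string O–C1–C14–C13(Me)–C12–C11, in which C11 and C14 are cis on the C12–C13 bond: this is a 6-substituted 2-alkoxy-4-methyl-5,6-dihydro-2H-pyran in open form.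

## Logic of the disconnections

**27 ⇒ 26 ⇒ 25.** The two acyl C–O bonds at C1 and C15 are cut, and the O–H bonds are exchanged for O–Si bonds. The allylic ester would ionise under zerovalent palladium and the tertiary ester would not survive the hydride steps, so both esters are made last. The gain is that everything earlier is ester-free. The demand is that fluoride must release a tertiary triethylsilyl ether and that the acylation must reach a tertiary carbinol under basic conditions that leave the epoxide closed.

**25 ⇒ 23 (through 24).** The ring bond C9–C10 is cut. It is an sp3–sp2 bond next to the Z olefin, whose geometry can be stored in a vinyl iodide, and C10 is not stereogenic. The macrocycle becomes an open chain. The demand is that the borane adds only to the terminal vinyl group of 23, that coupling outruns any reaction of the boron-bearing chain with the neighbouring epoxide, and that high dilution suppresses oligomers.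

**23 ⇒ 22 ⇒ 21.** The C10=C11 bond is cut (one carbon from an ylide) and the aldehyde is returned to the carbinol. C11 is the only carbon that can carry a directing hydroxyl for the epoxide and later become a ring methylene. The demand is a neutral oxidation and a low-temperature olefination that do not epimerise C12.

**21 ⇒ 20.** The two C–O bonds of the oxirane are cut. The C11 hydroxyl allows reagent-controlled oxygen delivery, and the Z olefin already fixes the cis relation of C11 and C14. The demand is L-(+)-tartrate, which for a nerol-type alcohol gives the (2S,3R)-epoxy alcohol, that is 12S,13R. The C1 hydroxyl must be masked, because a free (S)-carbinol next to C2=C3 is expected to be a competent substrate of the same reagent.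

**20 ⇒ 19 ⇒ 18 ⇒ 17.** Only O–Si and O–acyl bonds are cut. The primary hydroxyl is acylated first on steric grounds, the secondary one silylated, and the acyl group removed. The demand is clean discrimination between a primary and a secondary allylic hydroxyl.

**17 ⇒ 15 (through 16).** The O(C1)–C11 bond is re-formed and C11 raised to the acetal level. The ring stores the Z geometry of C12=C13 and keeps C1–O and C11–O distinct. The demand is hydrolysis that ionises only the acetal carbon, not the allylic C1–O bond, followed by 1,2-reduction of the open hydroxy enal.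

**15 ⇒ 11 + 14.** C1–C14 and O–C11 are cut together. This removes the ring, the C1 stereocentre and the Z olefin in one operation and divides the chain into a C1–C9 aldehyde and a four-carbon diene. The demand is a catalyst that discriminates the faces of a conjugated aldehyde with no help from C6, reaction at C=O only, and endo selectivity (needed only for homogeneity, since the acetal centre is erased).

**14 ⇒ 13 ⇒ 12.** One C–O bond and a γ C–H bond are re-formed, then the acetal is returned to the aldehyde. The demand is an elimination that gives the E enol ether.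

**11 ⇒ 10 ⇒ 9 ⇒ 7 + 8.** C2=C3 is cut after two redox adjustments. This gives a methyl ketone and a two-carbon phosphonate. The demand is E selectivity at a methyl ketone, which is only moderate and is handled by separation.

**7 ⇒ 6.** C8=C9 is cut. The ylide must carry both iodine and methyl, because C9 bears a methyl group. The demand is Z selectivity and reaction at the aldehyde in the presence of the ketone.

**6 ⇒ 4 (through 5) ⇒ 3 ⇒ 1 (through 2).** C3 and C8 are reconnected as the ring olefin of a cyclohexene, then the Si–O bond and the C15–O bond are cut. Both carbonyls and the C6 stereocentre come from one terpene. Ring carbons C3, C5, C6, C8 of 1 map onto C7, C5, C4, C3 of the target and the isopropenyl carbon onto C15, so the R configuration of 1 becomes 6R. The demand is hydration of the exocyclic olefin only.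

## Other disconnections considered

**Alternative 1:** The cut is C10–C11, made by a [3,3] shift inside a temporary ring. The seven-membered ketene acetal A2 (C15–O and C8–O tied to a C12 ketene carbon, C8 carrying an isopropenyl group) would rearrange on heating to the nine-membered lactone A1, in which C8=C9 must be Z.
- In its favour: the Z geometry would be enforced by the medium ring and not by a kinetic olefination, so on the fidelity of C8=C9 this route is the better of the two (the chosen plan relies on step 4). No chiral catalyst is needed, C6 again comes from the chiral pool, and the configuration at C8 in A2 is irrelevant.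
- Against it here: A1 solves only the C6–C11 region. The lactone carbon C12 is at the carboxyl level and must be taken down and extended by C13 and C14. The Z-C12=C13 unit, the epoxide and C1 would each need their own step, and the fourteen-membered ring still has to be closed elsewhere.
- Comparison: mechanistically the thermal pericyclic step is at least as robust as the catalytic cycloaddition. In step economy and in the number of stereo-elements set per operation the chosen plan is ahead, since its key step delivers C1 and the cis C12=C13 unit together.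

**Alternative 2:** The cut is C2–C3, taken as a triple bond. The acyclic diyne A4 with two propynyl ends would undergo ring-closing alkyne metathesis under a molybdenum alkylidyne of the type Mo(≡CAr)(OSiPh3)3 to the cycloalkyne A3.
- In its favour: closure at sp carbons has no geometric ambiguity, such catalysts tolerate epoxides, esters and silyl ethers, and the C15 acetate is already in place in A3. In ring-closure reliability and in avoiding a late tertiary acylation this alternative is the better.
- Against it here: the alkyne must afterwards become the E olefin with the methyl group on C3, the carbon distal to the C1 oxygen. Hydroxyl-directed trans-hydrometalation would be expected to place the metal on C2, and hydroalumination would endanger the acetate and the epoxide. C1 would also have to come from a separate asymmetric alkynylation and the epoxide from a separate epoxidation before ring closure.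
- Comparison: the ring closure is safer, but the stereo-elements are bought one at a time and the olefin unmasking adds steps of uncertain regiochemistry. Overall length would be equal at best.

**Alternative 3:** The cut is C9–C10. The seco vinyl epoxide A6 would be hydroborated at the vinyl group and the C10 borane coupled with the C9 vinyl iodide to give the macrocycle A5.
- In its favour: it is convergent, the Z geometry is transferred with retention, and no new stereocentre is formed. A5 has the structure of 25 and A6 that of 23, so this is the same ring closure as step 18 of the chosen plan and on this point the two are equal by construction, including the shared risk of a borane next to an epoxide.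
- Against it as the strategy-defining step: it does not say how C1 and the cis C12–C13 unit of A6 arise. Without the cycloaddition these would need an asymmetric C–C bond formation at C1 and an independent Z-selective construction of C12=C13, two operations instead of one.
- Comparison: the chosen plan is this alternative plus an economical supply of its seco compound.

Key step: step 10

Assumption: the (1S,2R)-aminoindanol-derived chromium complex is taken as the antipode that shields the Re face of the bound aldehyde; if a trial with a simple enal shows the opposite sense, its (1R,2S) mirror image is used and nothing else changes.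

## Route

Step 1
Reactants: 1 (R)-limonene
Product: 3 (R)-α-terpineol, via alkylmercury acetate 2 (not isolated)
Conditions: Hg(OAc)2, THF/H2O (1:1), rt; then NaOH (aq), NaBH4, 0 °C
Reagents that add atoms: water, O
Why: Markovnikov oxymercuration–demercuration should select the accessible 1,1-disubstituted exocyclic olefin over the trisubstituted ring olefin and give the tertiary alcohol; the stereocentre is not touched.

Step 2
Reactants: 3 (R)-α-terpineol
Product: 4 (R)-α-terpineol triethylsilyl ether
Conditions: Et3SiOTf, 2,6-lutidine, CH2Cl2, 0 °C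
Reagents that add atoms: triethylsilyl trifluoromethanesulfonate, CC[Si](CC)(CC)OS(=O)(=O)C(F)(F)F
Why: Silyl triflate silylation reaches a hindered tertiary alcohol; the triethylsilyl ether is expected to survive hydride, base and mild aqueous acid and to leave with fluoride at the end.

Step 3
Reactants: 4 (R)-α-terpineol triethylsilyl ether
Product: 6 (3R)-6-oxo-3-[2-(triethylsilyloxy)propan-2-yl]heptanal, via secondary ozonide 5 (not isolated)
Conditions: O3, CH2Cl2, −78 °C; then PPh3, −78 °C → rt
Reagents that add atoms: ozone, [O-][O+]=O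
Why: Ozonolysis (cycloaddition, cycloreversion and recombination to the ozonide, then phosphine reduction) cleaves the only olefin into the C3 methyl ketone and the C8 aldehyde; the keto aldehyde is used at once to avoid intramolecular aldol reaction.

Step 4
Reactants: 6 (3R)-6-oxo-3-[2-(triethylsilyloxy)propan-2-yl]heptanal
Product: 7 (5R,7Z)-8-iodo-5-[2-(triethylsilyloxy)propan-2-yl]non-7-en-2-one
Conditions: EtPPh3I, n-BuLi, THF, 0 °C; I2, −78 °C; NaN(SiMe3)2, −78 → −20 °C; then 6, −78 °C
Reagents that add atoms: ethyltriphenylphosphonium iodide, CC[P+](c1ccccc1)(c1ccccc1)c1ccccc1.[I-]; iodine, II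
Why: Stork–Zhao-type Wittig olefination with the α-iodo ylide: the non-stabilised ylide should react with the aldehyde far faster than with the methyl ketone at −78 °C, and kinetic oxaphosphetane formation places iodine cis to the chain (Z), which stores the C8=C9 geometry.

Step 5
Reactants: 7 (5R,7Z)-8-iodo-5-[2-(triethylsilyloxy)propan-2-yl]non-7-en-2-one; 8 triethyl phosphonoacetate
Product: 9 ethyl (2E,6R,8Z)-9-iodo-3-methyl-6-[2-(triethylsilyloxy)propan-2-yl]deca-2,8-dienoate
Conditions: NaH, THF, 0 → 50 °C
Reagents that add atoms: none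
Why: Horner–Wadsworth–Emmons olefination of the methyl ketone should place the ester trans to the longer chain (E); a minor Z ester is expected and is removed by chromatography here or after step 6.

Step 6
Reactants: 9 ethyl (2E,6R,8Z)-9-iodo-3-methyl-6-[2-(triethylsilyloxy)propan-2-yl]deca-2,8-dienoate
Product: 10 (2E,6R,8Z)-9-iodo-3-methyl-6-[2-(triethylsilyloxy)propan-2-yl]deca-2,8-dien-1-ol
Conditions: i-Bu2AlH, CH2Cl2, −78 °C
Reagents that add atoms: none
Why: 1,2-Reduction of the conjugated ester by the aluminium hydride at low temperature; the vinyl iodide and the silyl ether are inert.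

Step 7
Reactants: 10 (2E,6R,8Z)-9-iodo-3-methyl-6-[2-(triethylsilyloxy)propan-2-yl]deca-2,8-dien-1-ol
Product: 11 (2E,6R,8Z)-9-iodo-3-methyl-6-[2-(triethylsilyloxy)propan-2-yl]deca-2,8-dienal
Conditions: MnO2, CH2Cl2, rt
Reagents that add atoms: none
Why: Selective allylic oxidation on the MnO2 surface stops at the aldehyde and should keep the E geometry.

Step 8
Reactants: 12 3-methylbut-2-enal
Product: 13 1,1-dimethoxy-3-methylbut-2-ene
Conditions: HC(OMe)3, MeOH, NH4NO3 (cat.), rt
Reagents that add atoms: trimethyl orthoformate, COC(OC)OC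
Why: Acid-catalysed acetalisation with the orthoester as water scavenger; the weakly acidic ammonium salt avoids conjugate addition of methanol.

Step 9
Reactants: 13 1,1-dimethoxy-3-methylbut-2-ene
Product: 14 (E)-1-methoxy-3-methylbuta-1,3-diene
Conditions: KHSO4 (cat.), 140–160 °C, MeOH distilled off; fractional distillation
Reagents that add atoms: none
Why: Acid-catalysed 1,4-elimination of methanol (loss of a γ-proton from the allyl-stabilised oxocarbenium ion), the reaction type used to crack prenal acetals to 1-alkoxy-3-methylbutadienes; the E enol ether should predominate and any Z isomer is expected to be a spectator in step 10.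

Step 10
Reactants: 11 (2E,6R,8Z)-9-iodo-3-methyl-6-[2-(triethylsilyloxy)propan-2-yl]deca-2,8-dienal; 14 (E)-1-methoxy-3-methylbuta-1,3-diene
Product: 15 (2R,6S)-6-[(1E,5R,7Z)-8-iodo-2-methyl-5-[2-(triethylsilyloxy)propan-2-yl]nona-1,7-dien-1-yl]-2-methoxy-4-methyl-5,6-dihydro-2H-pyran
Conditions: 14 (3 equiv), (1S,2R)-[Cr(L)Cl] (5–10 mol %; H2L = Schiff base of 3-(1-adamantyl)-2-hydroxy-5-methylbenzaldehyde and cis-1-amino-2-indanol), 4 Å molecular sieves, neat or t-BuOMe, rt
Reagents that add atoms: none
Why: The trivalent chromium centre binds the aldehyde oxygen of 11, and the C=O acts as the 2π partner of a concerted, asynchronous [4+2] cycloaddition with 14 as the 4π partner; the closest known reaction type is the enantioselective hetero-Diels–Alder reaction of aldehydes with 1-alkoxy-1,3-dienes under tridentate Schiff-base chromium chloride catalysts. The dihydropyran is closed by intermolecular cycloaddition and not by cyclisation of a chain: C1–C14 and O–C11 form in the same step and C12=C13 appears as the ring olefin. Regiochemistry follows from polarity, the nucleophilic CH2 terminus of the diene (C14) bonding to the carbonyl carbon and the methoxy-bearing terminus (C11) to oxygen. C1 (6S in the pyran) is set by the catalyst, which should shield the Re face of the bound aldehyde so that the diene adds to the Si face; C6 is too remote to create a matched or mismatched pairing. The acetal carbon C11 (2R) follows from the endo approach, which places methoxy and the C6 substituent of the pyran cis; this centre is erased in step 11. The chemoselectivity needed is reaction at C=O and not at C2=C3, either as dienophile or as part of a heterodiene, and the β,β-disubstitution at C3 secures it by hindering both modes. Because a six-membered ring can only hold a cis olefin, C11 and C14 end up cis on C12=C13, which is the geometry of the later epoxide. The triethylsilyl ether and the vinyl iodide should not engage the catalyst and pass through unchanged.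

Step 11
Reactants: 15 (2R,6S)-6-[(1E,5R,7Z)-8-iodo-2-methyl-5-[2-(triethylsilyloxy)propan-2-yl]nona-1,7-dien-1-yl]-2-methoxy-4-methyl-5,6-dihydro-2H-pyran
Product: 17 (2Z,5S,6E,10R,12Z)-13-iodo-3,7-dimethyl-10-[2-(triethylsilyloxy)propan-2-yl]tetradeca-2,6,12-triene-1,5-diol, via lactol 16 (not isolated)
Conditions: PPTS (cat.), THF/H2O (4:1), rt; then NaHCO3, NaBH4, 0 °C
Reagents that add atoms: water, O
Why: Mild aqueous acid ionises only the acetal carbon (allyl-stabilised oxocarbenium ion) to the lactol, whose open Z-hydroxy enal form is reduced 1,2 by borohydride; methanol and cerium salts are avoided so that the lactol cannot return to an acetal, and C1 and the Z geometry fixed by the ring are untouched.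

Step 12
Reactants: 17 (2Z,5S,6E,10R,12Z)-13-iodo-3,7-dimethyl-10-[2-(triethylsilyloxy)propan-2-yl]tetradeca-2,6,12-triene-1,5-diol
Product: 18 (2Z,5S,6E,10R,12Z)-5-hydroxy-13-iodo-3,7-dimethyl-10-[2-(triethylsilyloxy)propan-2-yl]tetradeca-2,6,12-trien-1-yl pivalate
Conditions: t-BuCOCl, pyridine, CH2Cl2, −20 → 0 °C
Reagents that add atoms: pivaloyl chloride, CC(C)(C)C(Cl)=O
Why: Acylation with a bulky acid chloride at low temperature should select the primary over the secondary allylic hydroxyl on steric grounds.

Step 13
Reactants: 18 (2Z,5S,6E,10R,12Z)-5-hydroxy-13-iodo-3,7-dimethyl-10-[2-(triethylsilyloxy)propan-2-yl]tetradeca-2,6,12-trien-1-yl pivalate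
Product: 19 (2Z,5S,6E,10R,12Z)-5-(tert-butyldimethylsilyloxy)-13-iodo-3,7-dimethyl-10-[2-(triethylsilyloxy)propan-2-yl]tetradeca-2,6,12-trien-1-yl pivalate
Conditions: t-BuMe2SiOTf, 2,6-lutidine, CH2Cl2, −78 °C
Reagents that add atoms: tert-butyldimethylsilyl trifluoromethanesulfonate, CC(C)(C)[Si](C)(C)OS(=O)(=O)C(F)(F)F
Why: Silyl triflate silylation of the remaining secondary allylic alcohol masks the C1 hydroxyl for the epoxidation and the palladium step.

Step 14
Reactants: 19 (2Z,5S,6E,10R,12Z)-5-(tert-butyldimethylsilyloxy)-13-iodo-3,7-dimethyl-10-[2-(triethylsilyloxy)propan-2-yl]tetradeca-2,6,12-trien-1-yl pivalate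
Product: 20 (2Z,5S,6E,10R,12Z)-5-(tert-butyldimethylsilyloxy)-13-iodo-3,7-dimethyl-10-[2-(triethylsilyloxy)propan-2-yl]tetradeca-2,6,12-trien-1-ol
Conditions: i-Bu2AlH, CH2Cl2, −78 °C
Reagents that add atoms: none
Why: Reductive cleavage of the pivalate at low temperature frees the C11 hydroxyl; silyl ethers and the vinyl iodide are inert to the hydride.

Step 15
Reactants: 20 (2Z,5S,6E,10R,12Z)-5-(tert-butyldimethylsilyloxy)-13-iodo-3,7-dimethyl-10-[2-(triethylsilyloxy)propan-2-yl]tetradeca-2,6,12-trien-1-ol
Product: 21 [(2S,3R)-3-[(2S,3E,7R,9Z)-2-(tert-butyldimethylsilyloxy)-10-iodo-4-methyl-7-[2-(triethylsilyloxy)propan-2-yl]undeca-3,9-dien-1-yl]-3-methyloxiran-2-yl]methanol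
Conditions: Ti(OiPr)4 (cat.), L-(+)-diethyl tartrate, t-BuOOH, 4 Å molecular sieves, CH2Cl2, −20 °C
Reagents that add atoms: tert-butyl hydroperoxide, CC(C)(C)OO
Why: Sharpless asymmetric epoxidation: the titanium tartrate binds the C11 alkoxide and delivers oxygen to one face of the Z-trisubstituted olefin only, which with L-(+)-tartrate should give the (2S,3R)-epoxy alcohol (12S,13R, cis from the Z olefin); the other olefins are not allylic alcohols and should not react.

Step 16
Reactants: 21 [(2S,3R)-3-[(2S,3E,7R,9Z)-2-(tert-butyldimethylsilyloxy)-10-iodo-4-methyl-7-[2-(triethylsilyloxy)propan-2-yl]undeca-3,9-dien-1-yl]-3-methyloxiran-2-yl]methanol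
Product: 22 (2R,3R)-3-[(2S,3E,7R,9Z)-2-(tert-butyldimethylsilyloxy)-10-iodo-4-methyl-7-[2-(triethylsilyloxy)propan-2-yl]undeca-3,9-dien-1-yl]-3-methyloxirane-2-carbaldehyde
Conditions: Dess–Martin periodinane, NaHCO3, CH2Cl2, 0 °C → rt
Reagents that add atoms: none
Why: Buffered hypervalent-iodine oxidation is near neutral and should preserve the epoxide and the configuration at C12 (the descriptor changes only because the formyl group gains priority); the aldehyde is used crude.

Step 17
Reactants: 22 (2R,3R)-3-[(2S,3E,7R,9Z)-2-(tert-butyldimethylsilyloxy)-10-iodo-4-methyl-7-[2-(triethylsilyloxy)propan-2-yl]undeca-3,9-dien-1-yl]-3-methyloxirane-2-carbaldehyde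
Product: 23 (2R,3S)-3-ethenyl-2-[(2S,3E,7R,9Z)-2-(tert-butyldimethylsilyloxy)-10-iodo-4-methyl-7-[2-(triethylsilyloxy)propan-2-yl]undeca-3,9-dien-1-yl]-2-methyloxirane
Conditions: MePPh3Br, KN(SiMe3)2, THF, 0 °C; then 22, −78 → 0 °C
Reagents that add atoms: methyltriphenylphosphonium bromide, C[P+](c1ccccc1)(c1ccccc1)c1ccccc1.[Br-]
Why: Wittig methylenation of the epoxy aldehyde with the non-stabilised ylide at low temperature adds C10 and should be much faster than attack on the epoxide or epimerisation at C12.

Step 18
Reactants: 23 (2R,3S)-3-ethenyl-2-[(2S,3E,7R,9Z)-2-(tert-butyldimethylsilyloxy)-10-iodo-4-methyl-7-[2-(triethylsilyloxy)propan-2-yl]undeca-3,9-dien-1-yl]-2-methyloxirane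
Product: 25 (1S,2E,6R,8Z,12S,13R)-1-(tert-butyldimethylsilyloxy)-12,13-epoxy-3,9,13-trimethyl-6-[2-(triethylsilyloxy)propan-2-yl]cyclotetradeca-2,8-diene, via B-alkyl-9-BBN adduct 24 (not isolated)
Conditions: 9-BBN, THF, 0 °C → rt; then slow addition to Pd(dppf)Cl2, AsPh3, Cs2CO3, DMF/THF/H2O, rt → 45 °C, about 0.002 M
Reagents that add atoms: none
Why: Anti-Markovnikov hydroboration of the monosubstituted vinyl group (the trisubstituted olefins are far slower) places boron on C10; B-alkyl Suzuki–Miyaura coupling then proceeds by oxidative addition of zerovalent palladium into the C9–I bond, transmetalation of the hydroxyborate and reductive elimination with retention of the Z geometry. High dilution favours the fourteen-membered ring and no stereocentre is formed.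

Step 19
Reactants: 25 (1S,2E,6R,8Z,12S,13R)-1-(tert-butyldimethylsilyloxy)-12,13-epoxy-3,9,13-trimethyl-6-[2-(triethylsilyloxy)propan-2-yl]cyclotetradeca-2,8-diene
Product: 26 (1S,2E,6R,8Z,12S,13R)-12,13-epoxy-6-(2-hydroxypropan-2-yl)-3,9,13-trimethylcyclotetradeca-2,8-dien-1-ol
Conditions: Bu4NF, THF, rt → 45 °C
Reagents that add atoms: none
Why: Fluoride cleaves both Si–O bonds (secondary tert-butyldimethylsilyl and tertiary triethylsilyl); the epoxide is inert to fluoride and the alkoxides have no favourable ring size for opening it.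

Step 20
Reactants: 26 (1S,2E,6R,8Z,12S,13R)-12,13-epoxy-6-(2-hydroxypropan-2-yl)-3,9,13-trimethylcyclotetradeca-2,8-dien-1-ol
Product: 27 (1S,2E,6R,8Z,12S,13R)-1-acetoxy-6-(2-acetoxypropan-2-yl)-12,13-epoxy-3,9,13-trimethylcyclotetradeca-2,8-diene
Conditions: Ac2O, Et3N, DMAP, CH2Cl2, rt → 40 °C
Reagents that add atoms: acetic anhydride, CC(=O)OC(C)=O
Why: Nucleophilic catalysis by DMAP (acylpyridinium ion) should acylate the secondary allylic hydroxyl quickly and the tertiary one more slowly; the basic, Lewis-acid-free medium leaves the epoxide closed and no stereocentre is touched.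

## Compound list

1 | (R)-limonene, (4R)-1-methyl-4-(prop-1-en-2-yl)cyclohex-1-ene | CC1=CC[C@@H](CC1)C(C)=C | starting material
2 | {2-hydroxy-2-[(1R)-4-methylcyclohex-3-en-1-yl]propyl}mercury acetate (carbinol epimers) | CC1=CC[C@@H](CC1)C(C)(O)C[Hg]OC(C)=O | intermediate (not isolated)
3 | (R)-α-terpineol, 2-[(1R)-4-methylcyclohex-3-en-1-yl]propan-2-ol | CC1=CC[C@@H](CC1)C(C)(C)O | intermediate
4 | triethyl({2-[(1R)-4-methylcyclohex-3-en-1-yl]propan-2-yl}oxy)silane | CC1=CC[C@@H](CC1)C(C)(C)O[Si](CC)(CC)CC | intermediate
5 | secondary ozonide of 4, 1-methyl-4-[2-(triethylsilyloxy)propan-2-yl]-7,8,9-trioxabicyclo[4.2.1]nonane (ring stereocentre as in 4, bridgeheads undefined) | CC12CC[C@@H](C(C)(C)O[Si](CC)(CC)CC)CC(OO1)O2 | intermediate (not isolated)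
6 | (3R)-6-oxo-3-[2-(triethylsilyloxy)propan-2-yl]heptanal | CC(=O)CC[C@@H](C(C)(C)O[Si](CC)(CC)CC)CC=O | intermediate
7 | (5R,7Z)-8-iodo-5-[2-(triethylsilyloxy)propan-2-yl]non-7-en-2-one | CC(=O)CC[C@@H](C(C)(C)O[Si](CC)(CC)CC)C/C=C(/C)I | intermediate
8 | triethyl phosphonoacetate | CCOC(=O)CP(=O)(OCC)OCC | starting material
9 | ethyl (2E,6R,8Z)-9-iodo-3-methyl-6-[2-(triethylsilyloxy)propan-2-yl]deca-2,8-dienoate | CCOC(=O)/C=C(\C)CC[C@@H](C(C)(C)O[Si](CC)(CC)CC)C/C=C(/C)I | intermediate
10 | (2E,6R,8Z)-9-iodo-3-methyl-6-[2-(triethylsilyloxy)propan-2-yl]deca-2,8-dien-1-ol | OC/C=C(\C)CC[C@@H](C(C)(C)O[Si](CC)(CC)CC)C/C=C(/C)I | intermediate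
11 | (2E,6R,8Z)-9-iodo-3-methyl-6-[2-(triethylsilyloxy)propan-2-yl]deca-2,8-dienal | O=C/C=C(\C)CC[C@@H](C(C)(C)O[Si](CC)(CC)CC)C/C=C(/C)I | intermediate
12 | 3-methylbut-2-enal | CC(C)=CC=O | starting material
13 | 1,1-dimethoxy-3-methylbut-2-ene | COC(OC)C=C(C)C | intermediate
14 | (E)-1-methoxy-3-methylbuta-1,3-diene | CO/C=C/C(C)=C | intermediate
15 | (2R,6S)-6-[(1E,5R,7Z)-8-iodo-2-methyl-5-[2-(triethylsilyloxy)propan-2-yl]nona-1,7-dien-1-yl]-2-methoxy-4-methyl-5,6-dihydro-2H-pyran | CO[C@H]1C=C(C)C[C@H](O1)/C=C(\C)CC[C@@H](C(C)(C)O[Si](CC)(CC)CC)C/C=C(/C)I | intermediate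
16 | (6S)-6-[(1E,5R,7Z)-8-iodo-2-methyl-5-[2-(triethylsilyloxy)propan-2-yl]nona-1,7-dien-1-yl]-4-methyl-5,6-dihydro-2H-pyran-2-ol (anomers, in equilibrium with the Z-hydroxy enal) | OC1C=C(C)C[C@H](O1)/C=C(\C)CC[C@@H](C(C)(C)O[Si](CC)(CC)CC)C/C=C(/C)I | intermediate (not isolated)
17 | (2Z,5S,6E,10R,12Z)-13-iodo-3,7-dimethyl-10-[2-(triethylsilyloxy)propan-2-yl]tetradeca-2,6,12-triene-1,5-diol | OC/C=C(/C)C[C@H](O)/C=C(\C)CC[C@@H](C(C)(C)O[Si](CC)(CC)CC)C/C=C(/C)I | intermediate
18 | (2Z,5S,6E,10R,12Z)-5-hydroxy-13-iodo-3,7-dimethyl-10-[2-(triethylsilyloxy)propan-2-yl]tetradeca-2,6,12-trien-1-yl pivalate | CC(C)(C)C(=O)OC/C=C(/C)C[C@H](O)/C=C(\C)CC[C@@H](C(C)(C)O[Si](CC)(CC)CC)C/C=C(/C)I | intermediate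
19 | (2Z,5S,6E,10R,12Z)-5-(tert-butyldimethylsilyloxy)-13-iodo-3,7-dimethyl-10-[2-(triethylsilyloxy)propan-2-yl]tetradeca-2,6,12-trien-1-yl pivalate | CC(C)(C)C(=O)OC/C=C(/C)C[C@H](O[Si](C)(C)C(C)(C)C)/C=C(\C)CC[C@@H](C(C)(C)O[Si](CC)(CC)CC)C/C=C(/C)I | intermediate
20 | (2Z,5S,6E,10R,12Z)-5-(tert-butyldimethylsilyloxy)-13-iodo-3,7-dimethyl-10-[2-(triethylsilyloxy)propan-2-yl]tetradeca-2,6,12-trien-1-ol | OC/C=C(/C)C[C@H](O[Si](C)(C)C(C)(C)C)/C=C(\C)CC[C@@H](C(C)(C)O[Si](CC)(CC)CC)C/C=C(/C)I | intermediate
21 | [(2S,3R)-3-[(2S,3E,7R,9Z)-2-(tert-butyldimethylsilyloxy)-10-iodo-4-methyl-7-[2-(triethylsilyloxy)propan-2-yl]undeca-3,9-dien-1-yl]-3-methyloxiran-2-yl]methanol | OC[C@@H]1O[C@]1(C)C[C@H](O[Si](C)(C)C(C)(C)C)/C=C(\C)CC[C@@H](C(C)(C)O[Si](CC)(CC)CC)C/C=C(/C)I | intermediate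
22 | (2R,3R)-3-[(2S,3E,7R,9Z)-2-(tert-butyldimethylsilyloxy)-10-iodo-4-methyl-7-[2-(triethylsilyloxy)propan-2-yl]undeca-3,9-dien-1-yl]-3-methyloxirane-2-carbaldehyde | O=C[C@@H]1O[C@]1(C)C[C@H](O[Si](C)(C)C(C)(C)C)/C=C(\C)CC[C@@H](C(C)(C)O[Si](CC)(CC)CC)C/C=C(/C)I | intermediate
23 | (2R,3S)-3-ethenyl-2-[(2S,3E,7R,9Z)-2-(tert-butyldimethylsilyloxy)-10-iodo-4-methyl-7-[2-(triethylsilyloxy)propan-2-yl]undeca-3,9-dien-1-yl]-2-methyloxirane (12S,13R in ring numbering) | C=C[C@@H]1O[C@]1(C)C[C@H](O[Si](C)(C)C(C)(C)C)/C=C(\C)CC[C@@H](C(C)(C)O[Si](CC)(CC)CC)C/C=C(/C)I | intermediate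
24 | 9-[2-[(2S,3R)-3-[(2S,3E,7R,9Z)-2-(tert-butyldimethylsilyloxy)-10-iodo-4-methyl-7-[2-(triethylsilyloxy)propan-2-yl]undeca-3,9-dien-1-yl]-3-methyloxiran-2-yl]ethyl]-9-borabicyclo[3.3.1]nonane | B1(CC[C@@H]2O[C@]2(C)C[C@H](O[Si](C)(C)C(C)(C)C)/C=C(\C)CC[C@@H](C(C)(C)O[Si](CC)(CC)CC)C/C=C(/C)I)C3CCCC1CCC3 | intermediate (not isolated)
25 | (1S,2E,6R,8Z,12S,13R)-1-(tert-butyldimethylsilyloxy)-12,13-epoxy-3,9,13-trimethyl-6-[2-(triethylsilyloxy)propan-2-yl]cyclotetradeca-2,8-diene | CC(C)(C)[Si](C)(C)O[C@@H]1/C=C(\C)CC[C@@H](C(C)(C)O[Si](CC)(CC)CC)C/C=C(/C)CC[C@@H]2O[C@]2(C)C1 | intermediate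
26 | (1S,2E,6R,8Z,12S,13R)-12,13-epoxy-6-(2-hydroxypropan-2-yl)-3,9,13-trimethylcyclotetradeca-2,8-dien-1-ol | O[C@@H]1/C=C(\C)CC[C@@H](C(C)(C)O)C/C=C(/C)CC[C@@H]2O[C@]2(C)C1 | intermediate
27 | (1S,2E,6R,8Z,12S,13R)-1-acetoxy-6-(2-acetoxypropan-2-yl)-12,13-epoxy-3,9,13-trimethylcyclotetradeca-2,8-diene | CC(=O)O[C@@H]1/C=C(\C)CC[C@@H](C(C)(C)OC(C)=O)C/C=C(/C)CC[C@@H]2O[C@]2(C)C1 | target

## Step count and least certain steps

Total step count: 20. Longest linear sequence: 18 steps (steps 1–7 and 10–20, from 1 to 27); steps 8 and 9 form the two-step side branch to 14.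

**Step 10 (key step).** The cycloaddition may be slow or unselective, because a conjugated aldehyde is a weak heterodienophile and a mono-oxygenated diene a weak 4π partner. Oligomerisation of the diene at the Lewis acid could then outrun the union, and enantioface discrimination on a β,β-disubstituted enal could fall short. The fallback sets out from 11 and returns at 17, replacing the two-bond union by allylation and ring closure while keeping a six-membered ring as the guarantor of the cis C12=C13 geometry.
- Asymmetric methallylboration of 11 with (−)-Ipc2B(CH2C(CH3)=CH2) (from (−)-Ipc2BOMe and methallylmagnesium chloride, the antipode expected to add to the Si face) would give the homoallylic alcohol F1.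
- Acryloyl chloride and iPr2NEt would give the acrylate F2.
- Ring-closing metathesis with the second-generation Grubbs catalyst RuCl2(=CHPh)(PCy3)(H2IMes) would close the unsaturated lactone F3.
- Reduction with i-Bu2AlH at −78 °C would give lactol 16, which NaBH4 takes on to 17 as in step 11.

**Step 18.** Three processes threaten the ring closure: hydride transfer from the borane to the vinyl epoxide with allylic opening of the oxirane instead of hydroboration; 1,3-elimination from the borate (boron on C10 is γ to the C12–O bond) to a cyclopropyl carbinol under the basic coupling conditions; and intermolecular coupling to oligomers. The fallback sets out from 22 and returns at 25, avoiding any sp3 organometallic next to the epoxide.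
- A Takai-type olefination of 22 with Bu3SnCHBr2, CrCl2 and LiI would give the E-vinylstannane F4.
- A copper-mediated Stille-type ring closure with Cu(O2CC4H3S) (copper thiophene-2-carboxylate, monovalent copper) in N-methylpyrrolidone at high dilution, with no palladium to ionise the vinyl epoxide, would give the macrocyclic (8Z,10E)-diene epoxide F5.
- Diimide (2-nitrobenzenesulfonyl hydrazide, Et3N) should reduce only the disubstituted C10=C11 bond and give 25.

**Step 4.** Z selectivity may erode and conversion may be modest, as is typical of α-iodo ylides. Iodine transfer could give deiodinated or doubly iodinated olefin, and residual base could trigger intramolecular aldol reaction of the 1,6-keto aldehyde. The fallback sets out from 6 and returns at 7, building the halide geometry by cross-coupling.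
- Dibromo-olefination of the aldehyde (CBr4, PPh3, 0 °C; the ketone should be spared) would give the 1,1-dibromoalkene F6.
- Palladium-catalysed trans-selective Negishi monomethylation (MeZnCl, Pd(DPEphos)Cl2) should replace the bromide trans to the chain and give the Z-vinyl bromide F7.
- Copper-catalysed halide exchange (CuI, NaI, trans-N,N′-dimethylcyclohexane-1,2-diamine, dioxane, heat) would give 7 with retention.

**Step 5.** Geometric discrimination at a methyl ketone whose two α-substituents differ little in size is limited, so material would be lost as the Z ester, and the ketone may react slowly. The fallback sets out from 7 and returns at 9, fixing the geometry by syn-carbometalation instead of olefination.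
- Kinetic enolisation, phosphorylation and elimination (LiN(iPr)2, ClP(O)(OEt)2, then LiN(iPr)2, all at −78 °C to spare the vinyl iodide) would give the terminal alkyne F8.
- Zirconium-catalysed methylalumination (AlMe3, Cp2ZrCl2) and trapping of the alkenylalane with ClCO2Et would give 9 as the E isomer only.

## Further compounds

F1 | step 10 | (4S,5E,9R,11Z)-12-iodo-2,6-dimethyl-9-[2-(triethylsilyloxy)propan-2-yl]trideca-1,5,11-trien-4-ol | C=C(C)C[C@H](O)/C=C(\C)CC[C@@H](C(C)(C)O[Si](CC)(CC)CC)C/C=C(/C)I
F2 | step 10 | (4S,5E,9R,11Z)-12-iodo-2,6-dimethyl-9-[2-(triethylsilyloxy)propan-2-yl]trideca-1,5,11-trien-4-yl prop-2-enoate | C=CC(=O)O[C@@H](CC(C)=C)/C=C(\C)CC[C@@H](C(C)(C)O[Si](CC)(CC)CC)C/C=C(/C)I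
F3 | step 10 | (6S)-6-[(1E,5R,7Z)-8-iodo-2-methyl-5-[2-(triethylsilyloxy)propan-2-yl]nona-1,7-dien-1-yl]-4-methyl-5,6-dihydro-2H-pyran-2-one | O=C1C=C(C)C[C@H](O1)/C=C(\C)CC[C@@H](C(C)(C)O[Si](CC)(CC)CC)C/C=C(/C)I
F4 | step 18 | tributyl[(E)-2-[(2S,3R)-3-[(2S,3E,7R,9Z)-2-(tert-butyldimethylsilyloxy)-10-iodo-4-methyl-7-[2-(triethylsilyloxy)propan-2-yl]undeca-3,9-dien-1-yl]-3-methyloxiran-2-yl]ethenyl]stannane | CCCC[Sn](CCCC)(CCCC)/C=C/[C@@H]1O[C@]1(C)C[C@H](O[Si](C)(C)C(C)(C)C)/C=C(\C)CC[C@@H](C(C)(C)O[Si](CC)(CC)CC)C/C=C(/C)I
F5 | step 18 | (1S,2E,6R,8Z,10E,12S,13R)-1-(tert-butyldimethylsilyloxy)-12,13-epoxy-3,9,13-trimethyl-6-[2-(triethylsilyloxy)propan-2-yl]cyclotetradeca-2,8,10-triene | CC(C)(C)[Si](C)(C)O[C@@H]1/C=C(\C)CC[C@@H](C(C)(C)O[Si](CC)(CC)CC)C/C=C(C)\C=C\[C@@H]2O[C@]2(C)C1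
F6 | step 4 | (5R)-8,8-dibromo-5-[2-(triethylsilyloxy)propan-2-yl]oct-7-en-2-one | CC(=O)CC[C@@H](C(C)(C)O[Si](CC)(CC)CC)CC=C(Br)Br
F7 | step 4 | (5R,7Z)-8-bromo-5-[2-(triethylsilyloxy)propan-2-yl]non-7-en-2-one | CC(=O)CC[C@@H](C(C)(C)O[Si](CC)(CC)CC)C/C=C(/C)Br
F8 | step 5 | (5R,7Z)-8-iodo-5-[2-(triethylsilyloxy)propan-2-yl]non-7-en-1-yne | C#CCC[C@@H](C(C)(C)O[Si](CC)(CC)CC)C/C=C(/C)I
A1 | alternative 1 | (5Z,8R)-8-[(E)-5-(tert-butyldimethylsilyloxy)-3-methylpent-3-en-1-yl]-5,9,9-trimethyloxacyclonon-5-en-2-one | O=C1CC/C(C)=C\C[C@@H](CC/C(C)=C/CO[Si](C)(C)C(C)(C)C)C(C)(C)O1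
A2 | alternative 1 | (6R)-6-[(E)-5-(tert-butyldimethylsilyloxy)-3-methylpent-3-en-1-yl]-7,7-dimethyl-2-methylidene-4-(prop-1-en-2-yl)-1,3-dioxepane (either epimer at C4) | C=C1OC(C(C)=C)C[C@@H](CC/C(C)=C/CO[Si](C)(C)C(C)(C)C)C(C)(C)O1
A3 | alternative 2 | (1S,6R,8Z,12S,13R)-6-(2-acetoxypropan-2-yl)-12,13-epoxy-9,13-dimethyl-1-(triethylsilyloxy)cyclotetradec-8-en-2-yne | CC[Si](CC)(CC)O[C@@H]1C#CCC[C@@H](C(C)(C)OC(C)=O)C/C=C(/C)CC[C@@H]2O[C@]2(C)C1
A4 | alternative 2 | acyclic (10Z)-6,7-epoxy-6,10-dimethyl-4-(triethylsilyloxy)-13-(2-acetoxypropan-2-yl)octadec-10-ene-2,16-diyne with the configurations of A3 | CC#C[C@@H](O[Si](CC)(CC)CC)C[C@@]1(C)O[C@H]1CC/C(C)=C\C[C@@H](CCC#CC)C(C)(C)OC(C)=O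
A5 | alternative 3 | macrocyclic epoxy diene bis-silyl ether (same structure as 25) | CC(C)(C)[Si](C)(C)O[C@@H]1/C=C(\C)CC[C@@H](C(C)(C)O[Si](CC)(CC)CC)C/C=C(/C)CC[C@@H]2O[C@]2(C)C1
A6 | alternative 3 | seco vinyl epoxide with Z-vinyl iodide (same structure as 23) | C=C[C@@H]1O[C@]1(C)C[C@H](O[Si](C)(C)C(C)(C)C)/C=C(\C)CC[C@@H](C(C)(C)O[Si](CC)(CC)CC)C/C=C(/C)I
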